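The quinone ring (C1=O, C2–OH, C3–CH3, C4=O, C5–H, C6–nonadecyl) is divided into a four-carbon and a two-carbon piece. The contiguous C1–C2–C3–C4 unit, oxygenated at three of its atoms, is a disguised squarate ring. C5=C6 comes from a 1,1-disubstituted alkene. The key step is a strain-release ring expansion. A 4-alkenyl-4-hydroxycyclobutenone is heated, the four-membered ring opens to a dienylketene, and 6π electrocyclisation makes the C4–C5 bond. The regiodefined 1,4-dioxygenated carbocycle thus appears in one operation, and oxidation in the same flask gives the quinone. The precursor comes from dimethyl squarate, methyllithium and a C21 vinyl bromide.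

Key step: step 4

Remark: the target has no stereocentre and no stereogenic double bond, so it is achiral and a single compound. The only stereocentres on the route, the carbinol carbons of 2 and 9, are racemic and are erased later.

Step 1
Reactants: 1 dimethyl squarate (3,4-dimethoxycyclobut-3-ene-1,2-dione)
Product: 3 3-methoxy-4-methylcyclobut-3-ene-1,2-dione, via methyl carbinol 2 (not isolated)
Conditions: MeLi (1.05 equiv), THF, −78 °C; quench 1 M HCl; crude in CH2Cl2, conc. HCl (cat.), rt
Reagents that add atoms: methyllithium, [Li]C; water, O
Why: 1,2-addition of MeLi to one of the two equivalent carbonyls gives carbinol 2, and acid-catalysed ionisation, capture of the methoxy-stabilised cation by water and loss of methanol give the alkyl(alkoxy)cyclobutenedione, which is the standard squarate-to-cyclobutenedione sequence.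

Step 2
Reactants: 4 1-bromooctadecane; 5 2,3-dibromoprop-1-ene
Product: 7 2-bromohenicos-1-ene, via octadecylmagnesium bromide 6 (not isolated)
Conditions: Mg, THF, 45 °C; then 5 (1.2 equiv), CuI (5 mol %), 0 °C → rt
Reagents that add atoms: none
Why: This is Grignard formation followed by copper-catalysed allylic substitution, in which only the allylic C–Br bond of 5 reacts, SN2 and SN2' attack give the same product, and the vinylic bromide survives.

Step 3
Reactants: 7 2-bromohenicos-1-ene; 3 3-methoxy-4-methylcyclobut-3-ene-1,2-dione
Product: 9 (±)-4-(henicos-1-en-2-yl)-4-hydroxy-3-methoxy-2-methylcyclobut-2-en-1-one, via henicos-1-en-2-yllithium 8 (not isolated)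
Conditions: t-BuLi (2.0 equiv), Et2O–THF, −78 °C; then 3 in THF, −78 °C; sat. aq NH4Cl
Reagents that add atoms: none
Why: Bromine–lithium exchange is followed by 1,2-addition to the more electrophilic carbonyl of 3 (the one next to C–OMe, since the other is deactivated as a vinylogous ester), and the new carbinol centre forms as a racemate that step 4 erases.

Step 4
Reactants: 9 (±)-4-(henicos-1-en-2-yl)-4-hydroxy-3-methoxy-2-methylcyclobut-2-en-1-one
Product: 13 3-methoxy-2-methyl-5-nonadecylcyclohexa-2,5-diene-1,4-dione, via dienylketene 10 (not isolated), via cyclohexadienone 11 (not isolated), via hydroquinone 12 (not isolated)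
Conditions: toluene (0.02 M, degassed), reflux; cool to rt, then Ag2O (1.5 equiv)
Reagents that add atoms: none
Why: Heat cleaves the strained ring bond between the carbonyl carbon and the carbinol carbon of 9 in a conrotatory 4π electrocyclic opening, and the donor OH rotates outward, so the nonadecylvinyl group ends up cis to the ketene in 10. The six-membered carbocycle then closes by a thermal disrotatory 6π electrocyclisation in which the ketene carbon bonds to the terminal =CH2 (the C4–C5 bond of the target), giving dienone 11, whose tautomerisation to the aromatic hydroquinone 12 makes the cascade irreversible. Ag2O added to the cooled solution dehydrogenates 12 to quinone 13. The closest known reaction type is the Moore rearrangement of 4-alkenyl-4-hydroxycyclobutenones, the standard squarate route to substituted quinones. No stereocentre is formed and the racemic carbinol centre of 9 vanishes. The selectivity needed is regiochemical (nonadecyl next to the carbonyl flanked by C–OMe, ring H next to the carbonyl flanked by C–CH3) and is fixed by the connectivity of 9 because only one ring bond breaks and one forms, while the outward preference of OH and high dilution guard against lactonisation and ketene dimerisation.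

Step 5
Reactants: 13 3-methoxy-2-methyl-5-nonadecylcyclohexa-2,5-diene-1,4-dione
Product: 14 capiquinone C (3-hydroxy-2-methyl-5-nonadecylcyclohexa-2,5-diene-1,4-dione)
Conditions: 70% aq HClO4, 1,4-dioxane, rt
Reagents that add atoms: water, O
Why: This is acid-catalysed addition–elimination at the vinylogous methyl ester carbon, in which water adds and methanol leaves to give the stabilised vinylogous acid, and no other group in 13 is acid-labile.

Compound list
1 | dimethyl squarate (3,4-dimethoxycyclobut-3-ene-1,2-dione) | COC1=C(OC)C(=O)C1=O | starting material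
2 | (±)-4-hydroxy-2,3-dimethoxy-4-methylcyclobut-2-en-1-one | COC1=C(OC)C(C)(O)C1=O | intermediate
3 | 3-methoxy-4-methylcyclobut-3-ene-1,2-dione | COC1=C(C)C(=O)C1=O | intermediate
4 | 1-bromooctadecane | CCCCCCCCCCCCCCCCCCBr | starting material
5 | 2,3-dibromoprop-1-ene | C=C(Br)CBr | starting material
6 | octadecylmagnesium bromide | CCCCCCCCCCCCCCCCCC[Mg]Br | intermediate
7 | 2-bromohenicos-1-ene | CCCCCCCCCCCCCCCCCCCC(Br)=C | intermediate
8 | henicos-1-en-2-yllithium | CCCCCCCCCCCCCCCCCCCC([Li])=C | intermediate
9 | (±)-4-(henicos-1-en-2-yl)-4-hydroxy-3-methoxy-2-methylcyclobut-2-en-1-one | CCCCCCCCCCCCCCCCCCCC(=C)C1(O)C(OC)=C(C)C1=O | intermediate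
10 | (3Z)-4-hydroxy-3-methoxy-2-methyl-5-methylidenetetracosa-1,3-dien-1-one (dienylketene, alkenyl group cis to the ketene) | O=C=C(C)/C(OC)=C(/O)C(=C)CCCCCCCCCCCCCCCCCCC | intermediate
11 | 4-hydroxy-3-methoxy-2-methyl-5-nonadecylcyclohexa-2,4-dien-1-one | CCCCCCCCCCCCCCCCCCCC1=C(O)C(OC)=C(C)C(=O)C1 | intermediate
12 | 3-methoxy-2-methyl-5-nonadecylbenzene-1,4-diol | CCCCCCCCCCCCCCCCCCCc1cc(O)c(C)c(OC)c1O | intermediate
13 | 3-methoxy-2-methyl-5-nonadecylcyclohexa-2,5-diene-1,4-dione | CCCCCCCCCCCCCCCCCCCC1=CC(=O)C(C)=C(OC)C1=O | intermediate
14 | capiquinone C (3-hydroxy-2-methyl-5-nonadecylcyclohexa-2,5-diene-1,4-dione) | CCCCCCCCCCCCCCCCCCCC1=CC(=O)C(C)=C(O)C1=O | target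

Total step count: 5. Longest linear sequence: 4 steps (4 → 7 → 9 → 13 → 14, and equally 1 → 3 → 9 → 13 → 14).

Steps most likely to fail

Step 4. Partial inward rotation of the hydroxyl group, or a slow 6π closure, would let the free OH capture the ketene (lactonisation) or let the ketene oligomerise before the ring closes. The fallback removes the free hydroxyl. It sets out from 9, which is silylated (TMSOTf, 2,6-lutidine, CH2Cl2, −78 °C) to (±)-4-(henicos-1-en-2-yl)-3-methoxy-2-methyl-4-(trimethylsilyloxy)cyclobut-2-en-1-one F1. Thermolysis of this ether in refluxing toluene or p-xylene should give the monoprotected hydroquinone 3-methoxy-2-methyl-5-nonadecyl-4-(trimethylsilyloxy)phenol F2. Oxidative desilylation with ceric ammonium nitrate (MeCN–H2O, 0 °C) comes back to the route at 13.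

Step 3. The waxy bromide may precipitate at −78 °C, which leaves the exchange incomplete and unreacted t-BuLi free to attack 3. The basic vinyllithium may also deprotonate the ring methyl group or attack the vinylogous ester carbonyl. The fallback abandons cryogenic lithium chemistry. It sets out from 7, where direct magnesium insertion (Mg, 1,2-dibromoethane activation, THF, reflux) gives henicos-1-en-2-ylmagnesium bromide F3. This less basic reagent is added to 3 in THF at −20 °C in the presence of LaCl3·2LiCl, and after an NH4Cl quench the route is rejoined at 9.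

Step 5. Hydrolysis may be slow because the lipophilic quinone dissolves poorly in aqueous acid, and water or acid may add at the free C5–H position of the quinone in competition. The fallback moves the ether cleavage to the arene oxidation level. It sets out from 13, which is reduced (Na2S2O4, THF–H2O) to hydroquinone 12. Demethylation with BBr3 (CH2Cl2, −78 → 0 °C) gives 3-methyl-6-nonadecylbenzene-1,2,4-triol F4. Oxidation of this triol with air or Ag2O in Et2O comes back to the route at 14.

Further compounds
F1 | step 4 | (±)-4-(henicos-1-en-2-yl)-3-methoxy-2-methyl-4-(trimethylsilyloxy)cyclobut-2-en-1-one | CCCCCCCCCCCCCCCCCCCC(=C)C1(O[Si](C)(C)C)C(OC)=C(C)C1=O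
F2 | step 4 | 3-methoxy-2-methyl-5-nonadecyl-4-(trimethylsilyloxy)phenol | CCCCCCCCCCCCCCCCCCCc1cc(O)c(C)c(OC)c1O[Si](C)(C)C
F3 | step 3 | henicos-1-en-2-ylmagnesium bromide | CCCCCCCCCCCCCCCCCCCC([Mg]Br)=C
F4 | step 5 | 3-methyl-6-nonadecylbenzene-1,2,4-triol | CCCCCCCCCCCCCCCCCCCc1cc(O)c(C)c(O)c1O
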